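## The problem

Target 29 is a labdane: a decalin C1–C10 fused at C5–C10, with C20 on C10, C18 and C19 on C4, C17 on C8 and the chain C11–C16 on C9. Its six stereocentres sit on a trans-fused decalin in an unusual arrangement: C20, C19, C17 and H9 lie on one face, while H5, the C9 chain and the C8 hydroxyl lie on the other, so the chain is axial and anti to C20 (faces are called syn or anti to C20 below). Ring A carries the contiguous triad C3 (equatorial acetate), C4 (quaternary, axial C19, equatorial hydroxymethyl C18) and C5; ring B carries quaternary C10, the tertiary carbinol C8 and C9, with C11 and the C8 oxygen cis. Control can run in one direction only: C5 can set C10 through a trans alkylation, C5 and C10 together can set C4 if ring A closes through a chair, the axial C19 then steers hydride to C3, and C20 decides from which face C9 is reached. C8 is the awkward centre, because an external reagent that must add oxygen cis to an axial C9 chain meets that chain on one face and C20 on the other; the oxygen is better delivered from within the molecule. The 2-substituted buta-1,3-diene (acid, electrophiles, radicals), the tertiary C8 alcohol (elimination, ether closure onto an activated C12) and the secondary acetate beside a free primary alcohol (1,3-acyl shift) will not survive rough treatment, so diene and acetate must arrive late. The feature that opens the route is that O3 and O18 are 1,3-related across C4, and that C4 with C18 and C19 hangs on C5 exactly as the isopropenyl group of carvone hangs on its stereocentre. An isoxazoline C3=N–O–C18 is therefore the retron, and a nitrile oxide at C3 adding to that isopropenyl group closes ring A.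

## Retrosynthesis

**Diene and acetate.** Target 29 comes from its C18 silyl ether 28, and 28 from terminal alkyne 27 by an ene–yne cross-metathesis that cuts C13=C16 and C14=C15. Cutting C11–C12 or C9–C11 instead would need a diene-bearing nucleophile and would drag the diene through every later step. Here the diene appears after all halogen, tin and acid chemistry is over. Alkyne 27 comes from triol 25 through 26: the primary alcohol is silylated so that the acetate can be placed on C3. The forward steps must give the 2-substituted diene only and must free C18–OH without moving the acetate.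

**C13≡C14 and C12=C13.** Alkyne 25 comes from lactol 24 by a one-carbon alkyne homologation, 24 from enol ether 23, and 23 from lactol 22 by a Wittig reaction; 22 is the reduced form of lactone 21. Displacing a leaving group on C12 with a butadienyl metal would be shorter, but an activated C12 next to the C8 alkoxide closes a tetrahydrofuran. Carbonyl homologation never puts a leaving group on C12. Lactone 21 holds only C11 and C12 of the chain. The forward reactions need the lactols to open to their hydroxy aldehydes under basic conditions.

**C8–O.** Lactone 21 comes from iodolactone 20, and 20 from amide 18 by cutting C8–O (and C7–I). A carboxyl oxygen on the axial C9 arm can reach C8 only on its own face, which gives the cis relationship that an external oxidant cannot be trusted to give. Amide 18 lacks the C8 stereocentre and carries a plain C7=C8 alkene. The closure must be 5-exo and Markovnikov, and ring B must tolerate an anti addition that takes it out of its chair.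

**C9–C11.** Amide 18 comes from allylic alcohol 16 by a [3,3] shift that cuts C9–C11 and restores the C7–O bond. The shift is suprafacial, so the C7 oxygen (anti to C20) hands its face to C9, and that face is also the open one. Conjugate addition to the derived enone reaches the same face but leaves a C7 ketone to excise and C8 as an enolate carbon. Alcohol 16 has no chain and one ring B stereocentre. The rearrangement must outrun elimination at a carbon next to quaternary C10.

**C7–O (enone transposition).** Alcohol 16 comes from epoxy ketone 14 by a Wharton transposition, and 14 from enone 13. Carvone supplies oxygen at C9 and unsaturation at C7=C8, whereas the target needs carbon at C9; epoxidation trans to the C5–C4 bond followed by transposition moves the oxygen to C7 with a defined configuration. The forward step needs hydrazone formation at a crowded ketone.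

**Ring A adjustments.** Acetonide 13 comes from diol 12, 12 from hydroxy diketone 11 by hydride addition at C3, and 11 from isoxazoline 9 by N–O cleavage. These steps cut no skeletal bond. They ask for reduction of the saturated ketone in the presence of the enone, and for hydride to enter anti to C19.

**C3–C4 and O–C18 (key step).** Isoxazoline 9 comes from oxime 7 through nitrile oxide 8. This single cut removes ring A and the quaternary centre C4 and leaves a monocyclic carvone derivative. Neighbouring cuts (C4–C18 or C4–C5) would leave C4 to be built on an existing ring without carvone's help. The cycloaddition must close through a chair so that C19 ends axial.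

**C1–C10 and C10–C20.** Oxime 7 comes from acetal 5; 5 comes from methylcarvone 2 and iodide 4 by cutting C1–C10; 2 comes from carvone 1 by cutting C10–C20; 4 comes from commercial bromide 3. The order matters: the second group enters anti to the isopropenyl group, so the chain must come last.

## Roads not taken

**Alternative 1:** The cut is C4–C18, together with the C5–H bond. A bromomethylsilyl ether A1 of a 4-en-3-ol decalin, with its C3 oxygen anti to C20, would be treated with a tin hydride. The silylmethyl radical closes 5-exo onto C4, and the C5 radical takes hydrogen anti to C20, giving oxasilolane A2; Tamao oxidation would then reveal C18–OH. The merit is real: a tethered 5-exo closure fixes C18 cis to the tether oxygen with a certainty that the nitrile oxide closure, which must tolerate a developing C19/C20 diaxial contact, cannot match, and C5 is set in the same step. The weak points are specific to this target. The tether delivers C18 cis to O3, yet the target has them trans, so C3 must start epimeric and be inverted later by oxidation and reduction. The hydrogen transfer to the ring-fusion radical may not be fully trans-selective. Ring B of A2 carries nothing but a ketal at C9, so C17, the C8 carbinol and the anti chain must all be built from one carbonyl. The chosen plan sets against the better C4 control that C3 arrives at the ketone level and needs no inversion, that carvone supplies C17 and the ring B enone, and that the absolute configuration comes from the chiral pool.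

**Alternative 2:** The cut is C5–C10 and C8–C9, so ring B is made by a Diels–Alder reaction. Menthyloxy butenolide A3 and silyloxy diene A4 would combine endo and anti to the menthyloxy group to give adduct A5. Its merits are that C10, C9 and the C8 methyl are set in one step under auxiliary control, and that the acetal carbon C11 is already cis to the C1 carbonyl, which is the anti-to-C20 arrangement the target needs. In this respect it is better than the chosen plan, which earns C9 only late. The weak points are that the trisubstituted α-methyl butenolide is a sluggish dienophile, that C5 of A5 is an unfunctionalised methylene, and that the whole of ring A with C3, C4 and C5 remains to be built on it. The C8 methine would also still have to be hydroxylated cis to the C9 substituent. The chosen plan sets against it that one cycloaddition delivers ring A with C4, and that C5 is never in question.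

**Alternative 3:** The cut is C9–C11 and C8–O in one operation. Enone A6 (the oxidation product of 16) would take up the organocopper reagent made from Grignard reagent A7 at C9, and the resulting enolate would be oxidised at C8 by a molybdenum peroxide complex to give hydroxy ketone A8. It is the most convergent option: the complete chain arrives in one step, anti to C20 by axial attack, and the carbon skeleton would be finished about four steps earlier than in the chosen plan. For C9 it is as good as the [3,3] shift. The weak points lie at C8 and C7. The oxidant must approach C8 cis to the new axial chain, nearly eclipsing C9–C11, while the other face is 1,3-diaxial to C20, so neither face is clearly preferred. The C7 ketone must then be removed next to a tertiary alcohol with the diene present, where radical deoxygenation endangers the diene and hydrazone methods invite loss of the α-hydroxyl. The chosen plan spends more steps on the chain, but delivers O8 through a lactone, sheds the C7 oxygen as part of the sequence and makes the diene last.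

Key step: step 5

Remark on the chemistry: 2-(2-bromoethyl)-1,3-dioxolane 3 is taken as commercial and stands for acrolein at the aldehyde oxidation level, because direct Michael addition of the cross-conjugated enolate to acrolein or an acrylate invites a second, intramolecular Michael addition.

## Route

Step 1
Reactants: 1 (S)-(+)-carvone
Product: 2 trans-6-methylcarvone (5S,6R)-2,6-dimethyl-5-(prop-1-en-2-yl)cyclohex-2-en-1-one
Conditions: LiN(i-Pr)2, THF, −78 °C; MeI, −78 to 0 °C
Reagents that add atoms: iodomethane, CI
Why: Kinetic deprotonation gives the cross-conjugated α′ enolate, which is C-methylated (enolate alkylation); the minor 6-epimer is carried along because this centre is re-enolised in step 3.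

Step 2
Reactants: 3 2-(2-bromoethyl)-1,3-dioxolane
Product: 4 2-(2-iodoethyl)-1,3-dioxolane
Conditions: NaI, acetone, reflux
Reagents that add atoms: sodium iodide, [Na+].[I-]
Why: Finkelstein halide exchange driven by precipitation of NaBr; the iodide is the stronger electrophile needed for a hindered enolate.

Step 3
Reactants: 2 trans-6-methylcarvone; 4 2-(2-iodoethyl)-1,3-dioxolane
Product: 5 acetal ketone (5R,6R)-6-[2-(1,3-dioxolan-2-yl)ethyl]-2,6-dimethyl-5-(prop-1-en-2-yl)cyclohex-2-en-1-one
Conditions: LiN(i-Pr)2, THF, −78 to 0 °C; then 4, DMPU, −78 °C to rt
Reagents that add atoms: none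
Why: Alkylation of the tetrasubstituted α′ enolate; the electrophile enters anti to the neighbouring isopropenyl group, so the chain ends trans to it and the methyl cis, which sets C10 from C5.

Step 4
Reactants: 5 acetal ketone
Product: 7 aldoxime (5R,6R)-6-[(3E)-3-(hydroxyimino)propyl]-2,6-dimethyl-5-(prop-1-en-2-yl)cyclohex-2-en-1-one, via keto aldehyde 6 (not isolated)
Conditions: 1 M HCl, THF, rt; then NH2OH·HCl, NaOAc, EtOH–H2O, rt
Reagents that add atoms: hydroxylamine hydrochloride, Cl.NO
Why: Acetal hydrolysis followed by oxime condensation; the aldehyde condenses far faster than the conjugated ketone flanked by a quaternary carbon, and either oxime geometry serves in step 5.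

Step 5
Reactants: 7 aldoxime
Product: 9 tricyclic isoxazoline (ring A closed; C3=N–O–C18; 7-en-9-one in ring B), via nitrile oxide 8 (not isolated)
Conditions: aq NaOCl, CH2Cl2, 0 °C to rt, high dilution
Reagents that add atoms: none
Why: Hypochlorite chlorinates the aldoxime and loss of HCl gives nitrile oxide 8, which adds to the isopropenyl group in a concerted suprafacial [3+2] cycloaddition; the closest known reaction type is the intramolecular nitrile oxide–alkene cycloaddition onto a 1,1-disubstituted alkene that leaves a carbocycle-fused isoxazoline. Ring A closes as a six-membered carbocycle in the fused (exo) mode, the dipole carbon C3 bonding to the proximal alkene carbon C4; the isoxazoline closes at the same time as the five-membered cycloadduct ring, oxygen bonding to the terminal carbon C18. The only new stereocentre, C4, is controlled by C5 and C10: the tether leaves C10 equatorially and the alkene sits equatorially on C5, so ring A forms through a chair, and in a chair the nearly planar C3=N–O–C18 unit can reach only an equatorial C18, which forces C19 axial and syn to C20. The step needs chemoselectivity for the isopropenyl group over the enone alkene and for cyclisation over dimerisation to a furoxan: the three-atom tether cannot reach C7=C8, the electron-poor enone is a poor dipolarophile, and slow generation at high dilution keeps the dipole concentration low. Regiochemistry is fixed by the tether, since oxygen-to-C4 bonding would demand a bridged seven-membered ring.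

Step 6
Reactants: 9 tricyclic isoxazoline
Product: 11 hydroxy diketone (18-hydroxy-3,9-dioxo-7-ene), via hydroxy imine 10 (not isolated)
Conditions: Mo(CO)6, MeCN–H2O, 80 °C
Reagents that add atoms: water, O
Why: Reductive N–O cleavage of the isoxazoline by zerovalent molybdenum and hydrolysis of the β-hydroxy imine (isoxazoline as masked aldol); no hydrogenation is involved, so the enone survives, and the neutral medium spares the retro-aldol-prone hydroxymethyl ketone.

Step 7
Reactants: 11 hydroxy diketone
Product: 12 enone diol (3,18-dihydroxy-7-en-9-one; 3-OH equatorial)
Conditions: NaBH4, MeOH–CH2Cl2 (1:1), −78 °C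
Reagents that add atoms: none
Why: Chemoselective borohydride reduction of the saturated ketone beside the hindered conjugated one; hydride adds axially to C3 from the face anti to the axial C19 methyl, giving the equatorial alcohol trans to C18.

Step 8
Reactants: 12 enone diol
Product: 13 enone acetonide (3,18-O-isopropylidene)
Conditions: Me2C(OMe)2, PPTS, CH2Cl2, rt
Reagents that add atoms: 2,2-dimethoxypropane, COC(C)(C)OC
Why: Acetal exchange; the diequatorial 1,3-diol closes a fused 1,3-dioxane that protects both hydroxyls through the base, hydride and ylide steps.

Step 9
Reactants: 13 enone acetonide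
Product: 14 epoxy ketone (7,8-epoxide anti to C20)
Conditions: 30% H2O2, NaOH, MeOH, 0 °C
Reagents that add atoms: hydrogen peroxide, OO
Why: Weitz–Scheffer nucleophilic epoxidation; hydroperoxide adds axially to C7, trans to the C5–C4 bond as in carvone itself, so the epoxide lies anti to C20.

Step 10
Reactants: 14 epoxy ketone
Product: 16 allylic alcohol (8-en-7-ol; OH anti to C20), via epoxy hydrazone 15 (not isolated)
Conditions: N2H4·H2O, AcOH (cat.), MeOH, 0 °C to rt
Reagents that add atoms: none
Why: Wharton transposition: the epoxy hydrazone opens to a vinyl diazene that loses N2, placing the alkene at C8=C9; the C7–O bond is never broken, so its configuration is that of the epoxide.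

Step 11
Reactants: 16 allylic alcohol
Product: 18 amide (C9–CH2CONMe2 anti to C20; 7-ene), via ketene N,O-acetal 17 (not isolated)
Conditions: MeC(OMe)2NMe2, xylene, 140 °C
Reagents that add atoms: N,N-dimethylacetamide dimethyl acetal, CC(OC)(OC)N(C)C
Why: Eschenmoser–Claisen rearrangement; the [3,3] shift is suprafacial, so the pseudoaxial C7 oxygen passes its face to C9 and C11 arrives anti to C20, which is also the unhindered face.

Step 12
Reactants: 18 amide
Product: 20 iodolactone (8,12-olide; 7-iodide syn to C20), via iminium lactone iodide 19 (not isolated)
Conditions: I2, THF–H2O (1:1), rt, dark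
Reagents that add atoms: iodine, II; water, O
Why: Iodolactonization of a γ,δ-unsaturated amide; the amide oxygen on the axial C9 arm can reach C8 only on its own face (5-exo, Markovnikov) while iodine adds anti at C7, and water hydrolyses the iminium lactone. C8 is thus set by C9, with oxygen cis to C11 and C17 syn to C20.

Step 13
Reactants: 20 iodolactone
Product: 21 lactone (8,12-olide)
Conditions: Bu3SnH, AIBN (cat.), PhMe, 80 °C
Reagents that add atoms: none
Why: Radical-chain dehalogenation turns C7 into a methylene; no diene is present yet, so tin radicals have nothing else to attack.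

Step 14
Reactants: 21 lactone
Product: 22 lactol (12-hydroxy-8,12-epoxide; anomers)
Conditions: i-Bu2AlH, CH2Cl2, −78 °C
Reagents that add atoms: none
Why: Partial reduction of a lactone; the tetrahedral aluminate is stable at low temperature and gives the lactol on work-up.

Step 15
Reactants: 22 lactol
Product: 23 enol ether (13-methoxy-12-ene; free 8-OH; E/Z)
Conditions: MeOCH2PPh3Cl, KN(SiMe3)2, THF, 0 °C to rt
Reagents that add atoms: (methoxymethyl)triphenylphosphonium chloride, COC[P+](c1ccccc1)(c1ccccc1)c1ccccc1.[Cl-]
Why: Wittig methoxymethylenation of the open hydroxy aldehyde form of the lactol, with excess ylide because one equivalent is spent as base; the alkene geometry is irrelevant.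

Step 16
Reactants: 23 enol ether
Product: 24 triol lactol (C13 hemiacetal closed on O8; free 3-OH and 18-OH)
Conditions: 1 M HCl, THF, rt
Reagents that add atoms: water, O
Why: Acid hydrolysis of the enol ether gives the C13 aldehyde, which the C8 hydroxyl traps as a six-membered lactol; the same acid removes the acetonide, whose work is done.

Step 17
Reactants: 24 triol lactol
Product: 25 alkyne triol (13-yne; 3,8,18-triol)
Conditions: MeC(O)C(N2)P(O)(OMe)2, K2CO3, MeOH, rt
Reagents that add atoms: dimethyl (1-diazo-2-oxopropyl)phosphonate, COP(=O)(OC)C(=[N+]=[N-])C(C)=O
Why: Ohira–Bestmann (Seyferth–Gilbert) homologation of the aldehyde in equilibrium with the lactol; the carbonate base tolerates the free triol.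

Step 18
Reactants: 25 alkyne triol
Product: 26 silyl ether diol (18-O-TBS)
Conditions: TBSCl (1.1 equiv), imidazole, DMF, 0 °C
Reagents that add atoms: tert-butyldimethylsilyl chloride, CC(C)(C)[Si](C)(C)Cl
Why: Selective silylation of the primary alcohol over the hindered secondary and the tertiary one, so that acylation can be directed to C3.

Step 19
Reactants: 26 silyl ether diol
Product: 27 acetate (3-O-acetyl; 18-O-TBS; 8-OH free)
Conditions: Ac2O, pyridine, DMAP (cat.), CH2Cl2, rt
Reagents that add atoms: acetic anhydride, CC(=O)OC(C)=O
Why: DMAP-catalysed acylation of the secondary C3 alcohol; the tertiary C8 alcohol, flanked by an axial methyl and the C9 arm, is too hindered to react under these conditions.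

Step 20
Reactants: 27 acetate
Product: 28 silylated diene (18-O-TBS ether of the target)
Conditions: ethylene (1 atm), second-generation Grubbs catalyst (H2IMes)(PCy3)Cl2Ru=CHPh (5 mol%), CH2Cl2, rt
Reagents that add atoms: ethylene, C=C
Why: Ene–yne cross-metathesis: the ruthenium methylidene adds to the terminal alkyne and the vinyl carbene is released by ethylene as the 2-substituted buta-1,3-diene; the ethylene atmosphere suppresses secondary metathesis of the product.

Step 21
Reactants: 28 silylated diene
Product: 29 target compound CNP0313672.1
Conditions: HF·pyridine, pyridine–THF, 0 °C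
Reagents that add atoms: none
Why: Fluoride desilylation in a buffered, weakly acidic medium, which avoids the base-promoted 1,3-acyl shift from O3 to O18 and is too mild to ionise the tertiary alcohol or protonate the diene.

## Compound list

1 | (S)-(+)-carvone, (5S)-2-methyl-5-(prop-1-en-2-yl)cyclohex-2-en-1-one | CC1=CC[C@@H](CC1=O)C(C)=C | starting material
2 | trans-6-methylcarvone, (5S,6R)-2,6-dimethyl-5-(prop-1-en-2-yl)cyclohex-2-en-1-one (major epimer drawn; the 6-epimer converges in step 3) | CC1=CC[C@H](C(C)=C)[C@@H](C)C1=O | intermediate
3 | 2-(2-bromoethyl)-1,3-dioxolane | BrCCC1OCCO1 | starting material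
4 | 2-(2-iodoethyl)-1,3-dioxolane | ICCC1OCCO1 | intermediate
5 | acetal ketone, (5R,6R)-6-[2-(1,3-dioxolan-2-yl)ethyl]-2,6-dimethyl-5-(prop-1-en-2-yl)cyclohex-2-en-1-one (chain trans to isopropenyl) | CC1=CC[C@H](C(C)=C)[C@@](C)(CCC2OCCO2)C1=O | intermediate
6 | keto aldehyde, (5R,6R)-2,6-dimethyl-6-(3-oxopropyl)-5-(prop-1-en-2-yl)cyclohex-2-en-1-one (not isolated) | CC1=CC[C@H](C(C)=C)[C@@](C)(CCC=O)C1=O | intermediate
7 | aldoxime, (5R,6R)-6-[(3E)-3-(hydroxyimino)propyl]-2,6-dimethyl-5-(prop-1-en-2-yl)cyclohex-2-en-1-one | CC1=CC[C@H](C(C)=C)[C@@](C)(CC/C=N/O)C1=O | intermediate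
8 | nitrile oxide, 3-[(1R,6R)-1,3-dimethyl-2-oxo-6-(prop-1-en-2-yl)cyclohex-3-en-1-yl]propanenitrile oxide (not isolated) | CC1=CC[C@H](C(C)=C)[C@@](C)(CCC#[N+][O-])C1=O | intermediate
9 | tricyclic isoxazoline: trans-decalin 7-en-9-one (C17 on C8, C20 on C10) with isoxazoline C3=N–O–C18 fused at C3–C4; C19 axial and syn to C20, H5 anti to C20 | CC1=CC[C@H]2[C@@](C)(CCC3=NOC[C@]23C)C1=O | intermediate
10 | hydroxy imine: 18-hydroxy-3-imino-7-en-9-one (not isolated) | CC1=CC[C@H]2[C@@](C)(CCC(=N)[C@]2(C)CO)C1=O | intermediate
11 | hydroxy diketone: 18-hydroxy-7-ene-3,9-dione; C19 axial syn to C20, C18 equatorial | CC1=CC[C@H]2[C@@](C)(CCC(=O)[C@]2(C)CO)C1=O | intermediate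
12 | enone diol: 3,18-dihydroxy-7-en-9-one; 3-OH equatorial, trans to C18 | CC1=CC[C@H]2[C@@](C)(CC[C@@H](O)[C@]2(C)CO)C1=O | intermediate
13 | enone acetonide: 3,18-O-isopropylidene derivative of 12 | CC1=CC[C@H]2[C@@](C)(CC[C@H]3OC(C)(C)OC[C@]23C)C1=O | intermediate
14 | epoxy ketone: 7,8-epoxy-9-one, epoxide oxygen anti to C20, C17 syn to C20; 3,18-acetonide | C[C@]12O[C@H]1C[C@H]3[C@@](C)(CC[C@H]4OC(C)(C)OC[C@]34C)C2=O | intermediate
15 | epoxy hydrazone: C9 hydrazone of 14 (not isolated) | C[C@]12O[C@H]1C[C@H]3[C@@](C)(CC[C@H]4OC(C)(C)OC[C@]34C)C2=NN | intermediate
16 | allylic alcohol: 8-en-7-ol, 7-OH anti to C20; 3,18-acetonide | CC1=C[C@]2(C)CC[C@H]3OC(C)(C)OC[C@]3(C)[C@H]2C[C@@H]1O | intermediate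
17 | ketene N,O-acetal: 7-O-[1-(dimethylamino)ethenyl] ether of 16 (not isolated) | CC1=C[C@]2(C)CC[C@H]3OC(C)(C)OC[C@]3(C)[C@H]2C[C@@H]1OC(=C)N(C)C | intermediate
18 | amide: 7-ene with CH2CONMe2 on C9, axial and anti to C20 (H9 syn to C20); 3,18-acetonide | CC1=CC[C@H]2[C@@](C)(CC[C@H]3OC(C)(C)OC[C@]23C)[C@H]1CC(=O)N(C)C | intermediate
19 | iminium lactone iodide: O8–C12(=NMe2+) ring closed on the face of C11, 7-iodide syn to C20 (not isolated) | C[C@@]12OC(=[N+](C)C)C[C@@H]1[C@]3(C)CC[C@H]4OC(C)(C)OC[C@]4(C)[C@H]3C[C@H]2I.[I-] | intermediate
20 | iodolactone: 8,12-olide cis-fused at C8–C9 (O8 cis to C11, C17 syn to C20), 7-iodide trans to O8; 3,18-acetonide | C[C@@]12OC(=O)C[C@@H]1[C@]3(C)CC[C@H]4OC(C)(C)OC[C@]4(C)[C@H]3C[C@H]2I | intermediate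
21 | lactone: 8,12-olide, cis-fused at C8–C9; 3,18-acetonide | C[C@@]12OC(=O)C[C@@H]1[C@]3(C)CC[C@H]4OC(C)(C)OC[C@]4(C)[C@H]3CC2 | intermediate
22 | lactol: 12-hydroxy-8,12-epoxide (anomers at C12); 3,18-acetonide | C[C@@]12OC(O)C[C@@H]1[C@]3(C)CC[C@H]4OC(C)(C)OC[C@]4(C)[C@H]3CC2 | intermediate
23 | enol ether: C9–CH2–CH=CH–OMe (E/Z), free tertiary 8-OH; 3,18-acetonide | COC=CC[C@@H]1[C@]2(C)CC[C@H]3OC(C)(C)OC[C@]3(C)[C@H]2CC[C@]1(C)O | intermediate
24 | triol lactol: six-membered hemiacetal C13(OH)–O8 (anomers), free 3-OH and 18-OH | OC1CC[C@@H]2[C@]3(C)CC[C@@H](O)[C@](C)(CO)[C@H]3CC[C@]2(C)O1 | intermediate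
25 | alkyne triol: C9–CH2CH2–C≡CH, 3,8,18-triol | C#CCC[C@@H]1[C@]2(C)CC[C@@H](O)[C@](C)(CO)[C@H]2CC[C@]1(C)O | intermediate
26 | silyl ether diol: 18-O-tert-butyldimethylsilyl ether of 25 | C#CCC[C@@H]1[C@]2(C)CC[C@@H](O)[C@](C)(CO[Si](C)(C)C(C)(C)C)[C@H]2CC[C@]1(C)O | intermediate
27 | acetate: 3-O-acetyl-18-O-TBS alkyne, free 8-OH | C#CCC[C@@H]1[C@]2(C)CC[C@@H](OC(C)=O)[C@](C)(CO[Si](C)(C)C(C)(C)C)[C@H]2CC[C@]1(C)O | intermediate
28 | silylated diene: 18-O-TBS ether of the target | C=CC(=C)CC[C@@H]1[C@]2(C)CC[C@@H](OC(C)=O)[C@](C)(CO[Si](C)(C)C(C)(C)C)[C@H]2CC[C@]1(C)O | intermediate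
29 | CNP0313672.1: 3-acetoxy-8,18-dihydroxylabda-13(16),14-diene with the configuration of the SMILES | C=CC(=C)CC[C@@H]1[C@]2(C)CC[C@@H](OC(C)=O)[C@](C)(CO)[C@H]2CC[C@]1(C)O | target

## Step count and least certain steps

Total: 21 steps. Longest linear sequence: 20 steps (1 to 29 through steps 1 and 3–21); step 2 prepares the alkylating agent.

**Step 5 (key step).** The dipole may dimerise to a furoxan or the enone may be attacked by hypochlorite. The more serious risk is poor facial selectivity at C4, because the chair transition state must accept a developing C19/C20 diaxial contact and a boat would give the C4 epimer. Fallback, from 7: heat the oxime without oxidant (xylene, 140–180 °C, sealed vessel) so that its N–H nitrone tautomer adds to the isopropenyl group in a reversible intramolecular oxime–olefin cycloaddition, giving the N-unsubstituted isoxazolidine F1. N-Chlorination and dehydrochlorination (N-chlorosuccinimide, then Et3N) would then dehydrogenate F1 to the isoxazoline, and the route is rejoined at 9.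

**Step 3.** C-Alkylation of a tetrasubstituted, cross-conjugated enolate by a β-alkoxyalkyl iodide may be slow, so proton transfer back to 2, O-alkylation or a drop in facial selectivity can take over. Fallback, from 2: alkylate with allyl bromide, a much faster electrophile that also enters anti to the isopropenyl group, to give the allyl ketone F2. Hydroborate the monosubstituted alkene selectively with disiamylborane, oxidise with NaBO3·4H2O to the primary alcohol F3, and oxidise F3 with Dess–Martin periodinane to the aldehyde. The route is rejoined at 6, which continues with the oximation of step 4.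

**Step 10.** Hydrazone formation at C9, a ketone between two fully substituted carbons, may be too slow, so that hydrazine opens the epoxide or starting material returns. Fallback, from 14: reduce the ketone (NaBH4) to the epoxy alcohol F4, convert it with NaH, CS2 and MeI into the xanthate F5, and treat F5 with Bu3SnH and AIBN. The C9 radical opens the adjacent epoxide at C8–O and the resulting C7 alkoxy radical is reduced, rejoining the route at 16.

**Step 11.** The ketene N,O-acetal may eliminate to a diene instead of rearranging, because the new bond forms at a carbon next to quaternary C10 and the reaction needs 140 °C. Fallback, from 16: acetylate to the allylic acetate F6 and carry out an Ireland–Claisen rearrangement (LiN(i-Pr)2, Me3SiCl, −78 °C to rt, aqueous work-up) to the carboxylic acid F7. Iodolactonization of F7 (I2, NaHCO3, MeCN) rejoins the route at 20.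

**Step 12.** The tethered anti addition forces ring B out of its chair and needs iodonium formation on the face shielded by C20, so cyclisation may stall; the acid released could also open the acetonide. Fallback, from 18: protolactonization with MeSO3H in wet CH2Cl2, in which the C8 cation is captured by the amide oxygen without any antiperiplanar requirement and the iminium is hydrolysed. The acetonide is lost, giving the diol lactone F8, which is reprotected (Me2C(OMe)2, PPTS) to rejoin the route at 21 without the tin step.

## Further compounds

F1 | step 5 | N-unsubstituted isoxazolidine (C3–NH–O–C18 fused at C3–C4; C3 configuration not fixed) | CC1=CC[C@H]2[C@@](C)(CCC3NOC[C@]23C)C1=O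
F2 | step 3 | (5R,6R)-6-allyl-2,6-dimethyl-5-(prop-1-en-2-yl)cyclohex-2-en-1-one | CC1=CC[C@H](C(C)=C)[C@@](C)(CC=C)C1=O
F3 | step 3 | (5R,6R)-6-(3-hydroxypropyl)-2,6-dimethyl-5-(prop-1-en-2-yl)cyclohex-2-en-1-one | CC1=CC[C@H](C(C)=C)[C@@](C)(CCCO)C1=O
F4 | step 10 | epoxy alcohol: 7,8-epoxy-9-ol (either C9 epimer), 3,18-acetonide | C[C@]12O[C@H]1C[C@H]3[C@@](C)(CC[C@H]4OC(C)(C)OC[C@]34C)C2O
F5 | step 10 | S-methyl xanthate of F4 | C[C@]12O[C@H]1C[C@H]3[C@@](C)(CC[C@H]4OC(C)(C)OC[C@]34C)C2OC(=S)SC
F6 | step 11 | allylic acetate: 7-O-acetyl derivative of 16 | CC1=C[C@]2(C)CC[C@H]3OC(C)(C)OC[C@]3(C)[C@H]2C[C@@H]1OC(C)=O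
F7 | step 11 | carboxylic acid: 7-ene with CH2CO2H on C9, anti to C20; 3,18-acetonide | CC1=CC[C@H]2[C@@](C)(CC[C@H]3OC(C)(C)OC[C@]23C)[C@H]1CC(=O)O
F8 | step 12 | diol lactone: 8,12-olide with free 3-OH and 18-OH | C[C@@]12OC(=O)C[C@@H]1[C@]3(C)CC[C@@H](O)[C@](C)(CO)[C@H]3CC2
A1 | alternative 1 | (bromomethyl)dimethylsilyl ether of the 9,9-ethylenedioxy 4-en-3-ol, C3 oxygen anti to C20 | C[C@@]12CC[C@H](O[Si](C)(C)CBr)C(C)=C1CCCC24OCCO4
A2 | alternative 1 | trans-decalin with oxasilolane bridging O3 and C18, C9 dioxolane | C[C@@]12CC[C@@H]3O[Si](C)(C)C[C@]3(C)[C@H]1CCCC24OCCO4
A3 | alternative 2 | 5-menthyloxy-3-methylfuran-2(5H)-one | CC1=C[C@@H](O[C@H]2C[C@@H](C)CC[C@@H]2C(C)C)OC1=O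
A4 | alternative 2 | (Z)-3-(tert-butyldimethylsilyloxy)penta-1,3-diene | C/C=C(\O[Si](C)(C)C(C)(C)C)C=C
A5 | alternative 2 | cis-fused ring B lactone acetal with C7 silyl enol ether | C[C@H]1C(O[Si](C)(C)C(C)(C)C)=CC[C@@]2(C)C(=O)O[C@H](O[C@H]3C[C@@H](C)CC[C@@H]3C(C)C)[C@@H]12
A6 | alternative 3 | 8-en-7-one, 3,18-acetonide | CC1=C[C@]2(C)CC[C@H]3OC(C)(C)OC[C@]3(C)[C@H]2CC1=O
A7 | alternative 3 | 3-methylenepent-4-enylmagnesium bromide | C=CC(=C)CC[Mg]Br
A8 | alternative 3 | 8-hydroxy-7-ketone with the complete diene chain, 3,18-acetonide | C=CC(=C)CC[C@@H]1[C@]2(C)CC[C@H]3OC(C)(C)OC[C@]3(C)[C@H]2CC(=O)[C@]1(C)O
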